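Decide whether the next run should go hotter by asking first how much of the unreacted J stands free to meet X.

the same everywhere: J 0.20 M; L 0.600 equiv; time 15 s
- north-east: temperature 110 °C
- south: temperature 125 °C
- west: temperature 140 °C

    J + X ⇌ E + G (K1 = 0.39, k1 = 0.312 /M/s, Ea1 = 59.0 kJ/mol, ΔH1 = −43.0 kJ/mol)
    L ⇌ X, rate k2*(cs2 - [X]) while solid is left; crystals form when [X] > cs2 (cs2 = 0.077 M, k2 = 1.18 /s)
    J ⇌ Q (K3 = 0.673, k3 = 1.33 /s, Ea3 = 98.0 kJ/mol, ΔH3 = −40.0 kJ/mol)
    E → Z (k4 = 0.0734 /s, Ea4 = 101 kJ/mol)
    (constants at 110 °C)

- L is a solid; its amount is given per volume of the solution
- constants are those at 110 °C; use the activation energies and enthalpies for any other temperature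
- at the start none of L is in solution

- which of these there is most of at the end, counted by the J in it, north-east (E / Z / J)
- which of these there is most of at the end, counted by the J in it, south (E / Z / J)
- which of these there is most of at the end, counted by the J in it, west (E / Z / J)
- final amount of the leader among these, as a percentage of the J charged, in north-east
- final amount of the leader among these, as a percentage of the J charged, in south
- final amount of the leader among these, as a percentage of the J charged, in west

Call J and Q together the pool, and let the free share f be the fraction of the pool standing as J once the J ⇌ Q balance holds, the reciprocal of one plus its equilibrium constant: 59.8% in north-east. That exchange gives off heat, so its constant falls on warming and f rises to 70.5% in south and 78.7% in west.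

The flask can be solved at both ends. Early, once the balance holds and before anything has left the pool, J stands at f. Late, L is the limiting reagent: with 0.600 equiv charged, the pool keeps at least the remainder, and J cannot fall below 23.9% in north-east, 28.2% in south and 31.5% in west.

My own join of the two ends is a pseudo-first-order drain of the pool, with X held near 0.077 M while solid L lasts. Its rate constant is the forward constant of the J + X step times f times that concentration: 0.0144 /s in north-east, 0.0340 /s in south and 0.0726 /s in west. The balance may be assumed along the way because its half-life, 0.210 s in north-east, is far shorter than the 48.1 s of the drain there.

After 15 s this gives J 48.2% in north-east and 42.3% in south, still ahead of the 40.0% lost from the pool there. In west it gives 26.5%, under the floor, so the drain overruns the charge of L there and X cannot be held near 0.077 M to the end. I therefore call J the leader in north-east and south, leave west open with J somewhere between 31.5% and 78.7%, and would make west the next run to see what going hotter gives.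

The forecast names J, J and J as leaders, west included, at 51% (46% to 55%), 51% (45% to 56%) and 46% (38% to 53%), on the grounds that “Heating shifts the J/Q balance towards J”.

The simulation gives J at 49.8%, 50.4% and 47.1%, inside those ranges, and west holds Z at 38.4%. In south at 1.21 s, J enters the J + X step at 0.0083 of its forward rate into Q. Taking E and Z from the charge and multiplying by f gives 47.1% for J in west. South left until 1.0 min holds Z 48.6% and E 0.966%, so f gives 35.6%, and J stands at 35.5%.

(The rate constants are assumed; what happens was integrated by code.)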